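A time cannot be carried from one run to the next here: at 10.0 min the theta run has lost 6.00% of its starting material and the eta run 50.9%. So the clock has to be divided out, and the rate of target gain over the rate of starting-material loss does that.

| flask | starting material | precatalyst | temperature | remark | time |
|---|---|---|---|---|---|
| theta | 2.4 M | 0.60 mM | 85 °C | run made earlier |  |
| eta | 2.4 M | 0.90 mM | 118 °C | run made earlier |  |
| west | 2.4 M | 1.2 mM | 100 °C |  | 30 min |
| south-east | 2.4 M | 1.2 mM | 130 °C |  | 30 min |
| north-east | 2.4 M | 1.2 mM | 70 °C |  | 30 min |

| run | time / min | target / % | starting material / % |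
|---|---|---|---|
| theta | 4.00 | 0.4 | 98.0 |
| theta | 6.00 | 1.6 | 97.5 |
| theta | 10.0 | 2.8 | 94.0 |
| theta | 15.0 | 4.9 | 89.4 |
| theta | 30.0 | 12.7 | 72.9 |
| theta | 50.0 | 19.6 | 54.0 |
| eta | 0.667 | 1.3 | 97.0 |
| eta | 2.00 | 7.0 | 86.2 |
| eta | 3.00 | 10.1 | 77.1 |
| eta | 5.00 | 16.4 | 65.2 |
| eta | 8.00 | 22.8 | 55.1 |
| eta | 10.0 | 23.7 | 49.1 |

(readings scatter by 0.5 percentage points)

1. which flask leads in amount of target, in percent of the starting material charged ("all alike" within 1.5 percentage points) (west / south-east / north-east / all alike)
2. how much target is there at the end, in percent of the starting material charged: west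
3. how much target is there at the end, in percent of the starting material charged: south-east
4. how much target is there at the end, in percent of the starting material charged: north-east



The first estimate is a plain share. Target per starting material lost is 0.469 at 30.0 min in theta, and 0.466 at the end of eta, which looks constant. But a share over a whole run hides its latest part. Between the last two eta readings the gain over the loss is 0.150, and this marginal yield, target gained per starting material lost between two readings (the differential selectivity), is the number to follow. Yet that gain is comparable with its own scatter of 0.71 percentage points, so it could be noise. Theta's last step is firmer: 0.365, lower than the share. The readings thus point to a marginal yield that falls as conversion grows.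

A straight line through the two steps reaches zero near 55.8% conversion, and on that line target turns over at about 23.8%. One objection remains: at conversions of 46.0% and 44.9%, theta holds 19.6% and eta 22.8%, more in eta, so the two runs do not share one curve. That ceiling starts from the eta readings, the hotter run, so it is an estimate and no bound. My reckoning puts west a little below it, south-east, hotter, past the turn and lower, and north-east at the early share of a small conversion.

The forecast names west as the leader, with 35% there, 24% in south-east and 5% in north-east, holding that “Target is a steady 46% or so of the material consumed in both runs”. Its west stands above my ceiling.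

The flasks give 22.8% in west, 17.1% in south-east and 5.45% in north-east.

    starting material + catalyst ⇌ target + catalyst, rate k1*[starting material]*[catalyst] forward; the back reaction follows from the equilibrium constant (K = 2.70, k = 0.610 M⁻¹ s⁻¹, Ea = 51.0 kJ mol⁻¹, ΔH = 7.00 kJ mol⁻¹)
    target + catalyst ⇌ isomer of the product B + catalyst, rate k2*[catalyst]*[target] forward; the back reaction follows from the equilibrium constant (K = 4.60, k = 0.980 M⁻¹ s⁻¹, Ea = 46.0 kJ mol⁻¹, ΔH = 4.00 kJ mol⁻¹)
    precatalyst → catalyst (k = 0.00380 s⁻¹, Ea = 96.0 kJ mol⁻¹)
    starting material + catalyst ⇌ isomer of the product A + catalyst, rate k4*[starting material]*[catalyst] forward; the back reaction follows from the equilibrium constant (K = 0.380, k = 0.640 M⁻¹ s⁻¹, Ea = 61.0 kJ mol⁻¹, ΔH = −39.0 kJ mol⁻¹)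
    (constants at 100 °C)

In south-east at 30.0 min, target is made at 0.693 of the rate at which it is used up, each step taken net. West's marginal yield from 15.0 min to 30.0 min is 0.105, below the eta step's 0.150. In south-east, from 12 min to 30.0 min, it is −0.441, with target falling from 24.8% to 17.1%.

All runs are simulated with made-up constants; noise was put on by code.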